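**Retrosynthetic overview**

1. The target comes from its 6,8-bis(triisopropylsilyl) ether by fluoride. The oxolane is the last ring made, closed at the bond between its ring oxygen and C2 (the carbon that carries the dienyl chain), in the same operation that installs the C3 hydroxyl.
2. Key disconnection: oxolane O–C2 and C3–OH go back to an all-E 8-hydroxynona-1,3,5-trienyl isocoumarin (one stereocentre, no oxolane). The forward step is asymmetric epoxidation of the terminal olefin, then 5-endo opening of the transient dienyl oxirane by the secondary hydroxyl (a biomimetic polyene oxidation–cyclisation).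
3. Enabling feature: oxolane C2 is the allylic terminus of the buta-1,3-diene that is conjugated with C3=C4 of the pyranone ring, so positive charge building at C2 is delocalised. The oxygen on oxolane C5 reaches C2 through a five-membered array, and the C3 hydroxyl is vicinal and anti to the new C–O bond, which is the pattern left by invertive opening of a trans-epoxide of an E-olefin.
4. The trienol comes from Suzuki–Miyaura coupling of an isocoumarinyl (E,E)-iododiene (from the 3-carbaldehyde by Wittig and Takai homologations) with an (E)-alkenyl boronate made from (R)-pent-4-yn-2-ol, which supplies the C5 stereocentre.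
5. Ring order: purchased benzene ring (chlorinated first), then the pyranone ring by lateral lithiation, acylation and enol lactonisation, then the oxirane (temporary ring), then the oxolane.

Key step: step 9

Remark: the absolute sense of oxygen transfer in the epoxidation is assigned by analogy with simple (E)-disubstituted olefins, and (R)-pent-4-yn-2-ol is taken as a purchased compound (otherwise one step from (R)-propylene oxide and lithium acetylide).

**Route**

Step 1
Reactants: 1 methyl 2,4-dimethoxy-6-methylbenzoate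
Product: 2 methyl 3-chloro-4,6-dimethoxy-2-methylbenzoate
Conditions: SO2Cl2 (1.05 equiv), CH2Cl2, 0 °C
Reagents that add atoms: sulfuryl chloride, ClS(Cl)(=O)=O
Why: Electrophilic aromatic chlorination should occur at the ring position para to the 2-methoxy group and ortho to the 4-methoxy and methyl groups (the site between the two methoxy groups lacks para activation and is more crowded), which places chlorine next to the methyl group as the later C5 of the isocoumarin.

Step 2
Reactants: 2 methyl 3-chloro-4,6-dimethoxy-2-methylbenzoate; 3 ethyl diethoxyacetate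
Product: 5 5-chloro-3-(diethoxymethyl)-6,8-dimethoxy-1H-isochromen-1-one, via keto ester 4 (not isolated)
Conditions: LiN(iPr)2 (2.2 equiv), THF, −78 °C; 3 (1.2 equiv), −78 °C → rt; AcOH quench
Reagents that add atoms: none
Why: Lateral (benzylic) lithiation of the ortho-toluate and Claisen-type acylation by the glyoxylate acetal ester (no acidic α-hydrogen) give keto ester 4 as its enolate (second equivalent of base), whose oxygen should attack the neighbouring methyl ester on warming (enol lactonisation) and close the pyranone ring.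

Step 3
Reactants: 5 5-chloro-3-(diethoxymethyl)-6,8-dimethoxy-1H-isochromen-1-one
Product: 6 5-chloro-6,8-dihydroxy-1-oxo-1H-isochromene-3-carbaldehyde
Conditions: BBr3 (6 equiv), CH2Cl2, −78 °C → rt; then H2O
Reagents that add atoms: water, O
Why: BBr3 cleaves both aryl methyl ethers and the diethyl acetal (Lewis-acid ether cleavage), and hydrolytic work-up releases the two phenols and the aldehyde while the enol lactone should stay intact.

Step 4
Reactants: 6 5-chloro-6,8-dihydroxy-1-oxo-1H-isochromene-3-carbaldehyde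
Product: 7 5-chloro-1-oxo-6,8-bis[(triisopropylsilyl)oxy]-1H-isochromene-3-carbaldehyde
Conditions: iPr3SiOTf (2.5 equiv), 2,6-lutidine, CH2Cl2, 0 °C → rt
Reagents that add atoms: triisopropylsilyl trifluoromethanesulfonate, CC(C)[Si](C(C)C)(C(C)C)OS(=O)(=O)C(F)(F)F
Why: Silylation with the silyl triflate should cap both phenols, the hydrogen-bonded 8-hydroxyl included, as bulky silyl ethers that tolerate the mildly basic and oxidative steps ahead and leave under fluoride at the end.

Step 5
Reactants: 7 5-chloro-1-oxo-6,8-bis[(triisopropylsilyl)oxy]-1H-isochromene-3-carbaldehyde; 8 (triphenylphosphoranylidene)acetaldehyde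
Product: 9 (2E)-3-{5-chloro-1-oxo-6,8-bis[(triisopropylsilyl)oxy]-1H-isochromen-3-yl}prop-2-enal
Conditions: 8 (1.1 equiv), toluene, 60 °C
Reagents that add atoms: none
Why: Wittig reaction of the electron-poor heteroaryl aldehyde with the stabilised formyl ylide should give the (E)-enal with the usual E preference of stabilised ylides.

Step 6
Reactants: 9 (2E)-3-{5-chloro-1-oxo-6,8-bis[(triisopropylsilyl)oxy]-1H-isochromen-3-yl}prop-2-enal
Product: 10 5-chloro-3-[(1E,3E)-4-iodobuta-1,3-dien-1-yl]-6,8-bis[(triisopropylsilyl)oxy]-1H-isochromen-1-one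
Conditions: CrCl2 (6 equiv), CHI3 (2 equiv), THF–dioxane, 0 °C → rt, dark
Reagents that add atoms: iodoform, IC(I)I
Why: Takai iodo-olefination (addition of the geminal dichromium species from CHI3 and CrCl2 to the aldehyde, then elimination) should convert the enal into the (E)-iodoalkene without touching lactone or silyl ethers.

Step 7
Reactants: 11 (2R)-pent-4-yn-2-ol
Product: 12 (2R,4E)-5-(4,4,5,5-tetramethyl-1,3,2-dioxaborolan-2-yl)pent-4-en-2-ol
Conditions: B2pin2 (1.1 equiv), CuCl (5 mol %), Xantphos (5 mol %), NaOtBu (10 mol %), MeOH (2 equiv), THF, rt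
Reagents that add atoms: bis(pinacolato)diboron, CC1(C)OB(OC1(C)C)B1OC(C)(C)C(C)(C)O1
Why: Copper-catalysed borylcupration of the terminal alkyne (syn addition, boron at the terminal carbon) followed by protonation by methanol should give the (E)-alkenyl boronate, the carbinol stereocentre taking no part.

Step 8
Reactants: 10 5-chloro-3-[(1E,3E)-4-iodobuta-1,3-dien-1-yl]-6,8-bis[(triisopropylsilyl)oxy]-1H-isochromen-1-one; 12 (2R,4E)-5-(4,4,5,5-tetramethyl-1,3,2-dioxaborolan-2-yl)pent-4-en-2-ol
Product: 13 5-chloro-3-[(1E,3E,5E,8R)-8-hydroxynona-1,3,5-trien-1-yl]-6,8-bis[(triisopropylsilyl)oxy]-1H-isochromen-1-one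
Conditions: Pd(dppf)Cl2 (5 mol %), aq. K3PO4, THF, rt
Reagents that add atoms: none
Why: Suzuki–Miyaura coupling of the alkenyl iodide with the alkenyl boronate proceeds with retention of both olefin geometries, tolerates the free hydroxyl and, with a mild phosphate base at room temperature, should spare the aryl silyl ethers and the lactone.

Step 9
Reactants: 13 5-chloro-3-[(1E,3E,5E,8R)-8-hydroxynona-1,3,5-trien-1-yl]-6,8-bis[(triisopropylsilyl)oxy]-1H-isochromen-1-one
Product: 15 5-chloro-3-{(1E,3E)-4-[(2S,3R,5R)-3-hydroxy-5-methyloxolan-2-yl]buta-1,3-dien-1-yl}-6,8-bis[(triisopropylsilyl)oxy]-1H-isochromen-1-one, via dienyl epoxide 14 (not isolated)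
Conditions: D-fructose-derived ketone catalyst of the Shi epoxidation (1,2:4,5-di-O-isopropylidene-β-D-erythro-2,3-hexodiulo-2,6-pyranose, 0.3 equiv), KHSO5 (as Oxone, 1.4 equiv), K2CO3, Bu4NHSO4, Na2B4O7 buffer, MeCN–CH2(OMe)2–H2O, 0 °C; extraction; then camphor-10-sulfonic acid (0.1 equiv), CH2Cl2, −20 → 0 °C
Reagents that add atoms: potassium peroxymonosulfate, [K+].[O-]S(=O)(=O)OO
Why: The dioxirane formed from the ketone catalyst and KHSO5 transfers oxygen in a concerted spiro transition state to the 5,6-olefin of the trienyl chain, closing the transient oxirane of 14, and catalytic acid then lets the C8 hydroxyl open that oxirane at its dienyl-substituted carbon with inversion, closing the oxolane in the 5-endo mode (intramolecular backside C–O bond formation). The closest known reaction types are the Shi asymmetric epoxidation of conjugated dienes and the acid-catalysed endo-selective hydroxy-epoxide opening of vinyl oxiranes. The carbinol stereocentre (oxolane C3, R) is set by reagent control, the catalyst delivering oxygen to the face that gives the (R,R)-epoxide as with simple E-olefins, and the ether stereocentre (oxolane C2, S) follows stereospecifically from invertive opening of the trans-epoxide, which puts the dienyl group trans to the hydroxyl and, with the (R)-carbinol carried from 11, cis to the methyl group. Site selectivity among the four C=C bonds is secured by the substrate, because the 5,6-olefin is the alkyl-terminated, most electron-rich and least hindered end of a polyene whose other end is deactivated by the lactone, and the neighbouring hydroxyl can hydrogen-bond to the dioxirane. Regioselectivity of the opening (5-endo rather than 4-exo) is secured by the diene conjugated with the pyranone, which delocalises the positive charge building at the attacked carbon, and by the strain of the alternative oxetane. A slight excess of oxidant only, and removal of the basic aqueous phase before the acid is added, should keep the remaining diene from further oxidation and the epoxide from premature ionisation.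

Step 10
Reactants: 15 5-chloro-3-{(1E,3E)-4-[(2S,3R,5R)-3-hydroxy-5-methyloxolan-2-yl]buta-1,3-dien-1-yl}-6,8-bis[(triisopropylsilyl)oxy]-1H-isochromen-1-one
Product: 16 5-chloro-6,8-dihydroxy-3-{(1E,3E)-4-[(2S,3R,5R)-3-hydroxy-5-methyloxolan-2-yl]buta-1,3-dien-1-yl}-1H-isochromen-1-one
Conditions: Bu4NF (2.5 equiv), AcOH (2.5 equiv), THF, 0 °C
Reagents that add atoms: none
Why: Fluoride cleaves the two aryl silyl ethers through Si–F bond formation, and the acetic acid buffer should protect the phenols, the enol lactone and the allylic ether of the oxolane from base-induced damage.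

**Compound list**

1 | methyl 2,4-dimethoxy-6-methylbenzoate | COC(=O)c1c(C)cc(OC)cc1OC | starting material
2 | methyl 3-chloro-4,6-dimethoxy-2-methylbenzoate | COC(=O)c1c(C)c(Cl)c(OC)cc1OC | intermediate
3 | ethyl diethoxyacetate | CCOC(=O)C(OCC)OCC | starting material
4 | methyl 3-chloro-2-(3,3-diethoxy-2-oxopropyl)-4,6-dimethoxybenzoate | COC(=O)c1c(CC(=O)C(OCC)OCC)c(Cl)c(OC)cc1OC | intermediate
5 | 5-chloro-3-(diethoxymethyl)-6,8-dimethoxy-1H-isochromen-1-one | CCOC(OCC)c1cc2c(Cl)c(OC)cc(OC)c2c(=O)o1 | intermediate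
6 | 5-chloro-6,8-dihydroxy-1-oxo-1H-isochromene-3-carbaldehyde | O=Cc1cc2c(Cl)c(O)cc(O)c2c(=O)o1 | intermediate
7 | 5-chloro-1-oxo-6,8-bis[(triisopropylsilyl)oxy]-1H-isochromene-3-carbaldehyde | O=Cc1cc2c(Cl)c(O[Si](C(C)C)(C(C)C)C(C)C)cc(O[Si](C(C)C)(C(C)C)C(C)C)c2c(=O)o1 | intermediate
8 | (triphenylphosphoranylidene)acetaldehyde | O=CC=P(c1ccccc1)(c1ccccc1)c1ccccc1 | starting material
9 | (2E)-3-{5-chloro-1-oxo-6,8-bis[(triisopropylsilyl)oxy]-1H-isochromen-3-yl}prop-2-enal | O=C/C=C/c1cc2c(Cl)c(O[Si](C(C)C)(C(C)C)C(C)C)cc(O[Si](C(C)C)(C(C)C)C(C)C)c2c(=O)o1 | intermediate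
10 | 5-chloro-3-[(1E,3E)-4-iodobuta-1,3-dien-1-yl]-6,8-bis[(triisopropylsilyl)oxy]-1H-isochromen-1-one | I/C=C/C=C/c1cc2c(Cl)c(O[Si](C(C)C)(C(C)C)C(C)C)cc(O[Si](C(C)C)(C(C)C)C(C)C)c2c(=O)o1 | intermediate
11 | (2R)-pent-4-yn-2-ol | C[C@@H](O)CC#C | starting material
12 | (2R,4E)-5-(4,4,5,5-tetramethyl-1,3,2-dioxaborolan-2-yl)pent-4-en-2-ol | C[C@@H](O)C/C=C/B1OC(C)(C)C(C)(C)O1 | intermediate
13 | 5-chloro-3-[(1E,3E,5E,8R)-8-hydroxynona-1,3,5-trien-1-yl]-6,8-bis[(triisopropylsilyl)oxy]-1H-isochromen-1-one | C[C@@H](O)C/C=C/C=C/C=C/c1cc2c(Cl)c(O[Si](C(C)C)(C(C)C)C(C)C)cc(O[Si](C(C)C)(C(C)C)C(C)C)c2c(=O)o1 | intermediate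
14 | 5-chloro-3-[(1E,3E)-4-{(2R,3R)-3-[(2R)-2-hydroxypropyl]oxiran-2-yl}buta-1,3-dien-1-yl]-6,8-bis[(triisopropylsilyl)oxy]-1H-isochromen-1-one | C[C@@H](O)C[C@H]1O[C@@H]1/C=C/C=C/c2cc3c(Cl)c(O[Si](C(C)C)(C(C)C)C(C)C)cc(O[Si](C(C)C)(C(C)C)C(C)C)c3c(=O)o2 | intermediate
15 | 5-chloro-3-{(1E,3E)-4-[(2S,3R,5R)-3-hydroxy-5-methyloxolan-2-yl]buta-1,3-dien-1-yl}-6,8-bis[(triisopropylsilyl)oxy]-1H-isochromen-1-one | C[C@@H]1C[C@@H](O)[C@H](/C=C/C=C/c2cc3c(Cl)c(O[Si](C(C)C)(C(C)C)C(C)C)cc(O[Si](C(C)C)(C(C)C)C(C)C)c3c(=O)o2)O1 | intermediate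
16 | 5-chloro-6,8-dihydroxy-3-{(1E,3E)-4-[(2S,3R,5R)-3-hydroxy-5-methyloxolan-2-yl]buta-1,3-dien-1-yl}-1H-isochromen-1-one | C[C@@H]1C[C@@H](O)[C@H](/C=C/C=C/c2cc3c(Cl)c(O)cc(O)c3c(=O)o2)O1 | target

**Step count and risks**

Total step count: 10. Longest linear sequence: 9 (steps 1–6, 8, 9, 10).

The three steps most likely to fail:

Step 9 (key step). Oxygen transfer may go to another double bond or a second time to the polyene, or the dienyl epoxide may ionise before ring closure so that the invertive course at C2 is lost. The fallback moves the oxidative cyclisation to a small chlorodiene that has only one electron-rich double bond and attaches the isocoumarin afterwards; it sets out from 12 and 7 and returns at 15. Boronate 12 would be coupled at the carbon–iodine bond of (E)-1-chloro-2-iodoethene (Pd(PPh3)4, aq. K3PO4, THF) to give (2R,4E,6E)-7-chlorohepta-4,6-dien-2-ol F1. Shi epoxidation under the conditions of step 9, with the chloro-substituted olefin deactivated, should give (2R)-1-[(2R,3R)-3-[(E)-2-chloroethenyl]oxiran-2-yl]propan-2-ol F2, which on treatment with catalytic camphor-10-sulfonic acid should close to (2S,3R,5R)-2-[(E)-2-chloroethenyl]-5-methyloxolan-3-ol F3. In parallel, aldehyde 7 would be homologated by the boron-Wittig reaction (bis(pinacolboryl)methane, lithium 2,2,6,6-tetramethylpiperidide, THF, −78 °C) to 5-chloro-3-[(E)-2-(4,4,5,5-tetramethyl-1,3,2-dioxaborolan-2-yl)ethenyl]-6,8-bis[(triisopropylsilyl)oxy]-1H-isochromen-1-one F4. Suzuki–Miyaura coupling of the alkenyl chloride F3 with F4 (Pd(OAc)2, SPhos, K3PO4, THF–H2O) would then give 15, which is desilylated as in step 10.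

Step 2. The lithiated toluate may condense with itself, or the enolate oxygen may fail to attack the hindered, electron-rich methyl ester so that ring closure stalls in the flask. The fallback builds a 3-methylisocoumarin stepwise and oxidises the methyl group later; it sets out from 2 and returns at 7. Lithiated 2 would be acylated with N-methoxy-N-methylacetamide to methyl 3-chloro-4,6-dimethoxy-2-(2-oxopropyl)benzoate F5, which would be cyclised under acid catalysis (TsOH, toluene, reflux) to 5-chloro-6,8-dimethoxy-3-methyl-1H-isochromen-1-one F6. BBr3 would then give 5-chloro-6,8-dihydroxy-3-methyl-1H-isochromen-1-one F7, iPr3SiOTf and 2,6-lutidine would give 5-chloro-3-methyl-6,8-bis[(triisopropylsilyl)oxy]-1H-isochromen-1-one F8, and SeO2 (dioxane, reflux) should oxidise the 3-methyl group to aldehyde 7.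

Step 3. The Lewis acid may attack the unmasked aldehyde (bromination at the formyl carbon), or cleavage of the methyl ether next to chlorine may stay incomplete. The fallback exchanges the protecting groups before pyranone and aldehyde exist; it sets out from 2 and returns at 7. BBr3 would convert 2 into methyl 3-chloro-4,6-dihydroxy-2-methylbenzoate F9, and silylation (iPr3SiOTf, 2,6-lutidine) would give methyl 3-chloro-2-methyl-4,6-bis[(triisopropylsilyl)oxy]benzoate F10. Lateral lithiation and acylation with 3 as in step 2 would lead through methyl 3-chloro-2-(3,3-diethoxy-2-oxopropyl)-4,6-bis[(triisopropylsilyl)oxy]benzoate F11 to 5-chloro-3-(diethoxymethyl)-6,8-bis[(triisopropylsilyl)oxy]-1H-isochromen-1-one F12. Mild aqueous acid (CF3CO2H–H2O, CH2Cl2, 0 °C) would then hydrolyse the acetal to 7.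

Further compounds
F1 | step 9 | (2R,4E,6E)-7-chlorohepta-4,6-dien-2-ol | C[C@@H](O)C/C=C/C=C/Cl
F2 | step 9 | (2R)-1-[(2R,3R)-3-[(E)-2-chloroethenyl]oxiran-2-yl]propan-2-ol | C[C@@H](O)C[C@H]1O[C@@H]1/C=C/Cl
F3 | step 9 | (2S,3R,5R)-2-[(E)-2-chloroethenyl]-5-methyloxolan-3-ol | C[C@@H]1C[C@@H](O)[C@H](/C=C/Cl)O1
F4 | step 9 | 5-chloro-3-[(E)-2-(4,4,5,5-tetramethyl-1,3,2-dioxaborolan-2-yl)ethenyl]-6,8-bis[(triisopropylsilyl)oxy]-1H-isochromen-1-one | CC1(C)OB(/C=C/c2cc3c(Cl)c(O[Si](C(C)C)(C(C)C)C(C)C)cc(O[Si](C(C)C)(C(C)C)C(C)C)c3c(=O)o2)OC1(C)C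
F5 | step 2 | methyl 3-chloro-4,6-dimethoxy-2-(2-oxopropyl)benzoate | COC(=O)c1c(CC(C)=O)c(Cl)c(OC)cc1OC
F6 | step 2 | 5-chloro-6,8-dimethoxy-3-methyl-1H-isochromen-1-one | Cc1cc2c(Cl)c(OC)cc(OC)c2c(=O)o1
F7 | step 2 | 5-chloro-6,8-dihydroxy-3-methyl-1H-isochromen-1-one | Cc1cc2c(Cl)c(O)cc(O)c2c(=O)o1
F8 | step 2 | 5-chloro-3-methyl-6,8-bis[(triisopropylsilyl)oxy]-1H-isochromen-1-one | Cc1cc2c(Cl)c(O[Si](C(C)C)(C(C)C)C(C)C)cc(O[Si](C(C)C)(C(C)C)C(C)C)c2c(=O)o1
F9 | step 3 | methyl 3-chloro-4,6-dihydroxy-2-methylbenzoate | COC(=O)c1c(C)c(Cl)c(O)cc1O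
F10 | step 3 | methyl 3-chloro-2-methyl-4,6-bis[(triisopropylsilyl)oxy]benzoate | COC(=O)c1c(C)c(Cl)c(O[Si](C(C)C)(C(C)C)C(C)C)cc1O[Si](C(C)C)(C(C)C)C(C)C
F11 | step 3 | methyl 3-chloro-2-(3,3-diethoxy-2-oxopropyl)-4,6-bis[(triisopropylsilyl)oxy]benzoate | COC(=O)c1c(CC(=O)C(OCC)OCC)c(Cl)c(O[Si](C(C)C)(C(C)C)C(C)C)cc1O[Si](C(C)C)(C(C)C)C(C)C
F12 | step 3 | 5-chloro-3-(diethoxymethyl)-6,8-bis[(triisopropylsilyl)oxy]-1H-isochromen-1-one | CCOC(OCC)c1cc2c(Cl)c(O[Si](C(C)C)(C(C)C)C(C)C)cc(O[Si](C(C)C)(C(C)C)C(C)C)c2c(=O)o1
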